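**Retrosynthetic overview**

1. 16 ⇒ 14 + 15: one tin-mediated radical cascade (acyl addition to the vinyl group, 5-exo, then 7-endo with loss of PhSO2) closes the cyclopentane, then the cycloheptane, and unveils the α-methylene ketone.
2. 14 ⇒ 10 + 12 by cross-metathesis and selenoesterification; 10 ⇒ 7 by methyl addition at C10 and oxidation at C3.
3. 7 ⇒ 6: one Lewis-acid epoxide cascade closes the oxepane, then the cyclohexanone.
4. 6 ⇒ 1 by Shi bis-epoxidation, Eschenmoser methylenation and conjugate allylation with silyl trapping.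
5. Ring order: oxepane and cyclohexane (step 4), then cyclopentane and cycloheptane (step 10).

Assumption: atom labels C1–C24 follow squalene numbering (C2 = oxepane CMe2, C12–C13 = ethylene bridge, C23 = carbocyclic CMe2); 1 is bought as the pure (E)-isomer and 15 in ≥98% ee.

**Route**

Step 1
Reactants: 1 (5E)-6,10-dimethylundeca-5,9-dien-2-one ((E)-geranylacetone)
Product: 2 4-[(2R,3R)-3-{2-[(2R)-3,3-dimethyloxiran-2-yl]ethyl}-3-methyloxiran-2-yl]butan-2-one
Conditions: 1,2:4,5-di-O-isopropylidene-β-D-erythro-2,3-hexodiulo-2,6-pyranose (Shi ketone, 30 mol%), 2KHSO5·KHSO4·K2SO4 (Oxone), K2CO3, Bu4NHSO4, MeCN/CH2(OMe)2/aq. Na2B4O7, 0 °C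
Reagents that add atoms: potassium peroxymonosulfate KHSO5, [K+].[O-]S(=O)(=O)OO
Why: Shi asymmetric epoxidation: the chiral dioxirane epoxidises both electron-rich trisubstituted alkenes through the spiro transition state, setting C6 and C7 (and C3, erased later) as (R), while the ketone is inert.

Step 2
Reactants: 2 bis-epoxy methyl ketone
Product: 5 5-[(2R,3R)-3-{2-[(2R)-3,3-dimethyloxiran-2-yl]ethyl}-3-methyloxiran-2-yl]pent-1-en-3-one, via Mannich base 3 (not isolated), via methiodide 4 (not isolated)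
Conditions: LiN(iPr)2, THF, −78 °C; Me2N=CH2 I, −78 to 0 °C; then MeI; then aq. NaHCO3, CH2Cl2, 23 °C
Reagents that add atoms: Eschenmoser's salt (N,N-dimethylmethyleneiminium iodide), C=[N+](C)C.[I-]
Why: Eschenmoser methylenation: kinetic deprotonation on the methyl side, Mannich reaction, quaternisation and E1cB loss of trimethylamine give the vinyl ketone (C12 added) without touching the epoxides; no stereocentre is formed.

Step 3
Reactants: 5 bis-epoxy vinyl ketone
Product: 6 trimethyl({(3Z)-1-[(2R,3R)-3-{2-[(2R)-3,3-dimethyloxiran-2-yl]ethyl}-3-methyloxiran-2-yl]octa-3,7-dien-3-yl}oxy)silane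
Conditions: CH2=CHCH2MgBr, CuBr·SMe2 (1:1), Me3SiCl, THF, −78 °C; Et3N, pentane work-up
Reagents that add atoms: allylmagnesium bromide, C=CC[Mg]Br; chlorotrimethylsilane, C[Si](C)(C)Cl
Why: Chlorosilane-accelerated conjugate addition of an allylcopper reagent to the s-cis vinyl ketone with O-silylation of the enolate gives the regiodefined (Z)-enol silane (C10=C11) that enolisation of the saturated ketone could not deliver; no stereocentre is formed.

Step 4
Reactants: 6 bis-epoxy enol silane
Product: 7 (3R,5aR,6R,9aR)-6-(but-3-en-1-yl)-2,2,5a-trimethyl-3-[(trimethylsilyl)oxy]octahydro-1-benzoxepin-7(2H)-one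
Conditions: Me3SiOTf (0.3 equiv), 2,6-di-tert-butyl-4-methylpyridine, CH2Cl2, −78 °C
Reagents that add atoms: none
Why: Biomimetic epoxide-opening oxa-/carbacyclisation cascade: the silylated terminal epoxide is opened 7-endo at C2 by the internal epoxide oxygen, and the enol silane carbon C11 opens the resulting epoxonium ion at C6 with inversion through a chair, so oxepane and cyclohexanone form in one operation with trans C6/C7 fusion dictated by the trans epoxide, the C11 chain equatorial (also the thermodynamic α-ketone epimer) and the silyl group relayed from the enol oxygen to the C3 oxygen.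

Step 5
Reactants: 7 bicyclic ketone
Product: 9 (3R,5aR,6R,7S,9aR)-6-(but-3-en-1-yl)-2,2,5a,7-tetramethyldecahydro-1-benzoxepine-3,7-diol, via silyl ether 8 (not isolated)
Conditions: MeLi, CeCl3, THF, −78 °C; then K2CO3, MeOH, 23 °C
Reagents that add atoms: methyllithium, [Li]C
Why: Organocerium 1,2-addition (non-basic, so no enolisation): the axial trajectory is blocked by the syn-axial C6 methyl group, so methyl enters equatorially and gives the axial C10 alcohol cis to the C11 chain, after which methanolysis removes the trimethylsilyl ether.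

Step 6
Reactants: 9 diol
Product: 10 (5aR,6R,7S,9aR)-6-(but-3-en-1-yl)-7-hydroxy-2,2,5a,7-tetramethyloctahydro-1-benzoxepin-3(2H)-one
Conditions: Dess–Martin periodinane, NaHCO3, CH2Cl2, 23 °C
Reagents that add atoms: none
Why: Dess–Martin oxidation of the only secondary alcohol gives the oxepan-3-one while the tertiary alcohol and the alkene are inert; the C3 stereocentre is deliberately erased.

Step 7
Reactants: 11 2-(bromomethyl)prop-2-enoic acid
Product: 12 2-[(phenylsulfonyl)methyl]prop-2-enoic acid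
Conditions: PhSO2Na (1.1 equiv), MeOH, 65 °C
Reagents that add atoms: sodium benzenesulfinate, [Na+].[O-]S(=O)c1ccccc1
Why: S-alkylation of the sulfinate by the allylic bromide (SN2 and SN2′ give the same product); no stereocentre is formed.

Step 8
Reactants: 10 hydroxy ketone with terminal alkene, 12 sulfonyl acrylic acid
Product: 13 (2Z)-5-[(5aR,6R,7S,9aR)-7-hydroxy-2,2,5a,7-tetramethyl-3-oxodecahydro-1-benzoxepin-6-yl]-2-[(phenylsulfonyl)methyl]pent-2-enoic acid (chain trans to the carboxyl group)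
Conditions: second-generation Hoveyda–Grubbs catalyst RuCl2(H2IMes)(=CH-C6H4-2-OiPr) (10 mol%), 12 (3 equiv), CH2Cl2, 40 °C
Reagents that add atoms: none
Why: Olefin cross-metathesis of a terminal alkene with a 1,1-disubstituted acrylic acid releases ethene and gives the trisubstituted alkene with the chain trans to the carboxyl group (thermodynamic, as with methacrylates); no stereocentre is formed.

Step 9
Reactants: 13 enoic acid
Product: 14 Se-phenyl (2E)-5-[(5aR,6R,7S,9aR)-7-hydroxy-2,2,5a,7-tetramethyl-3-oxodecahydro-1-benzoxepin-6-yl]-2-[(phenylsulfonyl)methyl]pent-2-eneselenoate (same alkene geometry as 13)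
Conditions: N-(phenylseleno)phthalimide, Bu3P (premixed), CH2Cl2, −30 to 0 °C
Reagents that add atoms: N-(phenylseleno)phthalimide, O=C1N([Se]c2ccccc2)C(=O)c2ccccc12
Why: Phosphine-mediated selenoesterification of the acid (acyloxyphosphonium then selenolate attack) gives the acyl-radical precursor and tolerates the free tertiary alcohol and the ketone; no stereocentre is formed.

Step 10
Reactants: 14 selenoester, 15 (3R)-3,7-dimethylocta-1,6-dien-3-ol ((R)-linalool)
Product: 16 (5aR,6R,7S,9aR)-7-hydroxy-6-{2-[(1R,3aR,5R,8aR)-1-hydroxy-1,4,4-trimethyl-6-methylidene-7-oxodecahydroazulen-5-yl]ethyl}-2,2,5a,7-tetramethyloctahydro-1-benzoxepin-3(2H)-one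
Conditions: (Bu3Sn)2 (1.2 equiv), 15 (20 equiv, excess recovered), PhH, 80 °C, sunlamp, 14 added over 10 h
Reagents that add atoms: none
Why: Proposed new method: Bu3Sn• abstracts PhSe from 14, the α,β-unsaturated acyl radical adds to the terminal vinyl carbon of 15 (C16–C17), the secondary C18 radical closes 5-exo onto the trisubstituted alkene through the Beckwith chair (C18/C22 cis, both new bonds expected anti to the C19 oxygen, whose configuration comes unchanged from 15), and the tertiary C23 radical closes 7-endo on the enone β-carbon C14 (chair-like, chain pseudo-equatorial) with β-scission of PhSO2•, which unveils the exo-methylene ketone and regenerates Bu3Sn• from the distannane; no hydrogen donor is present, so the slow steps are not intercepted; closest known types are acyl-radical cascade cyclisations of selenoesters, radical addition–cyclisation of linalool and SH2′ allyl-sulfone terminations.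

**Compound list**

1 | (5E)-6,10-dimethylundeca-5,9-dien-2-one | CC(=O)CC/C=C(\C)CCC=C(C)C | starting material
2 | 4-[(2R,3R)-3-{2-[(2R)-3,3-dimethyloxiran-2-yl]ethyl}-3-methyloxiran-2-yl]butan-2-one | CC(=O)CC[C@H]1O[C@]1(C)CC[C@H]1OC1(C)C | intermediate
3 | 1-(dimethylamino)-5-[(2R,3R)-3-{2-[(2R)-3,3-dimethyloxiran-2-yl]ethyl}-3-methyloxiran-2-yl]pentan-3-one (Mannich base) | CN(C)CCC(=O)CC[C@H]1O[C@]1(C)CC[C@H]1OC1(C)C | intermediate (not isolated)
4 | trimethylammonium iodide of 3 (methiodide) | C[N+](C)(C)CCC(=O)CC[C@H]1O[C@]1(C)CC[C@H]1OC1(C)C.[I-] | intermediate (not isolated)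
5 | 5-[(2R,3R)-3-{2-[(2R)-3,3-dimethyloxiran-2-yl]ethyl}-3-methyloxiran-2-yl]pent-1-en-3-one | C=CC(=O)CC[C@H]1O[C@]1(C)CC[C@H]1OC1(C)C | intermediate
6 | trimethyl({(3Z)-1-[(2R,3R)-3-{2-[(2R)-3,3-dimethyloxiran-2-yl]ethyl}-3-methyloxiran-2-yl]octa-3,7-dien-3-yl}oxy)silane | C=CCC/C=C(\O[Si](C)(C)C)CC[C@H]1O[C@]1(C)CC[C@H]1OC1(C)C | intermediate
7 | (3R,5aR,6R,9aR)-6-(but-3-en-1-yl)-2,2,5a-trimethyl-3-[(trimethylsilyl)oxy]octahydro-1-benzoxepin-7(2H)-one | C=CCC[C@@H]1[C@@]2(C)CC[C@@H](O[Si](C)(C)C)C(C)(C)O[C@@H]2CCC1=O | intermediate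
8 | (3R,5aR,6R,7S,9aR)-6-(but-3-en-1-yl)-2,2,5a,7-tetramethyl-3-[(trimethylsilyl)oxy]decahydro-1-benzoxepin-7-ol | C=CCC[C@@H]1[C@@]2(C)CC[C@@H](O[Si](C)(C)C)C(C)(C)O[C@@H]2CC[C@]1(C)O | intermediate (not isolated)
9 | (3R,5aR,6R,7S,9aR)-6-(but-3-en-1-yl)-2,2,5a,7-tetramethyldecahydro-1-benzoxepine-3,7-diol | C=CCC[C@@H]1[C@@]2(C)CC[C@@H](O)C(C)(C)O[C@@H]2CC[C@]1(C)O | intermediate
10 | (5aR,6R,7S,9aR)-6-(but-3-en-1-yl)-7-hydroxy-2,2,5a,7-tetramethyloctahydro-1-benzoxepin-3(2H)-one | C=CCC[C@@H]1[C@@]2(C)CCC(=O)C(C)(C)O[C@@H]2CC[C@]1(C)O | intermediate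
11 | 2-(bromomethyl)prop-2-enoic acid | C=C(CBr)C(=O)O | starting material
12 | 2-[(phenylsulfonyl)methyl]prop-2-enoic acid | C=C(CS(=O)(=O)c1ccccc1)C(=O)O | intermediate
13 | (2Z)-5-[(5aR,6R,7S,9aR)-7-hydroxy-2,2,5a,7-tetramethyl-3-oxodecahydro-1-benzoxepin-6-yl]-2-[(phenylsulfonyl)methyl]pent-2-enoic acid | OC(=O)/C(CS(=O)(=O)c1ccccc1)=C/CC[C@@H]1[C@@]2(C)CCC(=O)C(C)(C)O[C@@H]2CC[C@]1(C)O | intermediate
14 | Se-phenyl (2E)-5-[(5aR,6R,7S,9aR)-7-hydroxy-2,2,5a,7-tetramethyl-3-oxodecahydro-1-benzoxepin-6-yl]-2-[(phenylsulfonyl)methyl]pent-2-eneselenoate | O=C([Se]c1ccccc1)/C(CS(=O)(=O)c1ccccc1)=C/CC[C@@H]1[C@@]2(C)CCC(=O)C(C)(C)O[C@@H]2CC[C@]1(C)O | intermediate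
15 | (3R)-3,7-dimethylocta-1,6-dien-3-ol ((R)-linalool) | C=C[C@](C)(O)CCC=C(C)C | starting material
16 | (5aR,6R,7S,9aR)-7-hydroxy-6-{2-[(1R,3aR,5R,8aR)-1-hydroxy-1,4,4-trimethyl-6-methylidene-7-oxodecahydroazulen-5-yl]ethyl}-2,2,5a,7-tetramethyloctahydro-1-benzoxepin-3(2H)-one | C=C1C(=O)C[C@@H]2[C@@H](CC[C@@]2(C)O)C(C)(C)[C@H]1CC[C@@H]1[C@@]2(C)CCC(=O)C(C)(C)O[C@@H]2CC[C@]1(C)O | target

**Step count**

Total steps: 10. Longest linear sequence: 9 (steps 1–6, 8, 9, 10).

**Steps most likely to fail, with fallbacks**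

Step 10 is the least secure. The intermolecular addition of the acyl radical to an unactivated vinyl group is slow. The 7-endo closure joins a quaternary to a tertiary carbon. PhSO2• can scramble the allyl sulfone. Above all, the facial sense of the 5-exo closure relative to C19 is not secured by precedent: a simple steric reading of the chair (oxygen pseudo-axial, methyl pseudo-equatorial) predicts the oxygen syn to the new bonds, in which case the C18/C22/C14 diastereomer of 16 would be the main product. The fallback sets out from 10 and comes back at 16, with every stereocentre set by a stereospecific event. Ozonolysis of 10 (O3, then Me2S) gives the keto aldehyde F1, the Ohira–Bestmann reagent (K2CO3, MeOH) gives the terminal alkyne F2, and PdCl2(PPh3)2/CuI-catalysed coupling with acetyl chloride (Et3N) gives the ynone F3. Separately, ring-closing metathesis of (S)-linalool (the enantiomer of 15; second-generation Grubbs catalyst RuCl2(=CHPh)(H2IMes)(PCy3)) gives (S)-1-methylcyclopent-2-en-1-ol F4, which is acylated (EtMgBr, then isobutyryl chloride) to the tertiary allylic isobutyrate F5. Ireland–Claisen rearrangement (LiN(iPr)2, Me3SiCl, THF, −78 to 65 °C) transfers the carbinol chirality suprafacially to C22 and gives the acid F6 with the quaternary C23 in place. Photoredox decarboxylation of F6 ([Ir(dF(CF3)ppy)2(dtbbpy)]PF6, Cs2CO3, blue light) and Giese addition of the tertiary radical to F3 gives the enone F7 (acetyl cis to the quaternary carbon). m-CPBA epoxidises the cyclopentene on the face away from the quaternary substituent to give the epoxide F8. LiN(SiMe3)2 forms the methyl-side enolate, which opens the epoxide at its secondary carbon with inversion and closes the seven-membered ring to the hydroxy enone F9, setting C18 and C19. Conjugate reduction with [(Ph3P)CuH]6 delivers hydride to C14 from the convex face, the enolate is trapped with Eschenmoser's salt to give the Mannich base F10, and this loses dimethylamine on warming with silica gel in toluene to give 16.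

Step 8 may stall because the hindered, acidic, 1,1-disubstituted partner 12 is a poor metathesis substrate. The fallback sets out from 10 and comes back at 13. Ozonolysis gives the aldehyde F1 (as above), then one-pot conjugate addition of PhSO2Na to triethyl 2-phosphonoacrylate followed by Horner–Wadsworth–Emmons olefination of F1 gives the ethyl ester F11, and LiOH hydrolysis returns 13.

Step 3 may give 1,2-addition or polymerisation of the vinyl ketone instead of clean conjugate allylation. The fallback sets out from 5 and comes back at 6. Deliberate 1,2-addition of CH2=CHCH2MgBr (THF, −78 °C) gives the 1,5-dien-3-ol F12, and anionic oxy-Cope rearrangement (KH, 18-crown-6, THF, 0 °C) delivers the same regiodefined enolate, which Me3SiCl traps as 6.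

Step 4 is not among the three because enol-silane-terminated bis-epoxide cascades of this exact type are established.

**Further compounds**

F1 | step 10 | 3-[(5aR,6R,7S,9aR)-7-hydroxy-2,2,5a,7-tetramethyl-3-oxodecahydro-1-benzoxepin-6-yl]propanal | O=CCC[C@@H]1[C@@]2(C)CCC(=O)C(C)(C)O[C@@H]2CC[C@]1(C)O
F2 | step 10 | (5aR,6R,7S,9aR)-6-(but-3-yn-1-yl)-7-hydroxy-2,2,5a,7-tetramethyloctahydro-1-benzoxepin-3(2H)-one | C#CCC[C@@H]1[C@@]2(C)CCC(=O)C(C)(C)O[C@@H]2CC[C@]1(C)O
F3 | step 10 | (5aR,6R,7S,9aR)-7-hydroxy-2,2,5a,7-tetramethyl-6-(5-oxohex-3-yn-1-yl)octahydro-1-benzoxepin-3(2H)-one | CC(=O)C#CCC[C@@H]1[C@@]2(C)CCC(=O)C(C)(C)O[C@@H]2CC[C@]1(C)O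
F4 | step 10 | (1S)-1-methylcyclopent-2-en-1-ol | O[C@]1(C)C=CCC1
F5 | step 10 | (1S)-1-methylcyclopent-2-en-1-yl 2-methylpropanoate | CC(C)C(=O)O[C@]1(C)C=CCC1
F6 | step 10 | 2-methyl-2-[(1R)-3-methylcyclopent-2-en-1-yl]propanoic acid | CC1=C[C@@H](CC1)C(C)(C)C(=O)O
F7 | step 10 | (3Z)-4-{2-[(5aR,6R,7S,9aR)-7-hydroxy-2,2,5a,7-tetramethyl-3-oxodecahydro-1-benzoxepin-6-yl]ethyl}-5-methyl-5-[(1R)-3-methylcyclopent-2-en-1-yl]hex-3-en-2-one | CC(=O)/C=C(/CC[C@@H]1[C@@]2(C)CCC(=O)C(C)(C)O[C@@H]2CC[C@]1(C)O)C(C)(C)[C@H]1C=C(C)CC1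
F8 | step 10 | epoxide of F7 at the cyclopentene, oxygen on the face opposite to the quaternary substituent | CC(=O)/C=C(/CC[C@@H]1[C@@]2(C)CCC(=O)C(C)(C)O[C@@H]2CC[C@]1(C)O)C(C)(C)[C@H]1[C@@H]2O[C@]2(C)CC1
F9 | step 10 | (5aR,6R,7S,9aR)-7-hydroxy-6-{2-[(1R,3aR,8aR)-1-hydroxy-1,4,4-trimethyl-7-oxo-1,2,3,3a,4,7,8,8a-octahydroazulen-5-yl]ethyl}-2,2,5a,7-tetramethyloctahydro-1-benzoxepin-3(2H)-one | O=C1C[C@@H]2[C@@H](CC[C@@]2(C)O)C(C)(C)C(CC[C@@H]2[C@@]3(C)CCC(=O)C(C)(C)O[C@@H]3CC[C@]2(C)O)=C1
F10 | step 10 | 6-[(dimethylamino)methyl] analogue of 16 in place of the 6-methylidene group (Mannich base, both C6 epimers) | CN(C)CC1C(=O)C[C@@H]2[C@@H](CC[C@@]2(C)O)C(C)(C)[C@H]1CC[C@@H]1[C@@]2(C)CCC(=O)C(C)(C)O[C@@H]2CC[C@]1(C)O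
F11 | step 8 | ethyl ester of 13 | CCOC(=O)/C(CS(=O)(=O)c1ccccc1)=C/CC[C@@H]1[C@@]2(C)CCC(=O)C(C)(C)O[C@@H]2CC[C@]1(C)O
F12 | step 3 | 3-ethenyl-1-[(2R,3R)-3-{2-[(2R)-3,3-dimethyloxiran-2-yl]ethyl}-3-methyloxiran-2-yl]hex-5-en-3-ol (both carbinol epimers) | C=CCC(O)(C=C)CC[C@H]1O[C@]1(C)CC[C@H]1OC1(C)C
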